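**Plan**

- Retrosynthetic cuts: first the chelated chromone 5‑O–CH3 bond and the CH2–C5 diarylmethane bond. Behind them, the chromone pyranone ring is cut at C4–C4a, C2–C3 and O1–C2, and the isochromanone δ‑lactone ring at C3–C4 and O2–C1.
- Enabling feature: C4 of the isochromanone is a benzylic CH2 lying between arene carbon C4a and the stereogenic C3. The δ‑lactone ring therefore opens to an enolisable homophthalic anhydride plus acetaldehyde, with a removable CO2H left on C4.
- Forward order: atraric acid is taken to the dibenzyl homophthalic anhydride, and the anhydride–acetaldehyde cycloaddition closes the δ‑lactone ring. Decarboxylation and debenzylation follow. The pyranone ring is built separately on symmetric 4‑hydroxy‑2,6‑dimethoxybenzaldehyde. The halves are joined at C5 by Friedel–Crafts benzylation, and the chromone 5‑OMe is cleaved last.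
- Stereochemistry: the only stereocentre, C3 (R), comes from catalyst‑controlled Si‑face addition to acetaldehyde in the cycloaddition. The transient C4 centre is erased by decarboxylation.

Key step: step 5

Assumption: the pseudoenantiomer of the squaramide in step 5 is chosen so that it directs the anhydride enol to the Si face of acetaldehyde (3R).

**Route**

Step 1
Reactants: 1 methyl 2,4‑dihydroxy‑3,6‑dimethylbenzoate (atraric acid)
Product: 2 methyl 2,4‑bis(benzyloxy)‑3,6‑dimethylbenzoate
Conditions: BnBr (2.5 equiv), K2CO3, cat. Bu4NI, DMF, 70 °C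
Reagents that add atoms: benzyl bromide BrCc1ccccc1
Why: Williamson etherification of both phenols (warm DMF is needed for the ester‑chelated 2‑OH) installs benzyl ethers that survive amide base, hydroxide and Ac2O and leave later by hydrogenolysis.

Step 2
Reactants: 2 methyl 2,4‑bis(benzyloxy)‑3,6‑dimethylbenzoate
Product: 4 2‑[3,5‑bis(benzyloxy)‑2‑(methoxycarbonyl)‑4‑methylphenyl]acetic acid, via laterally lithiated toluate 3 (not isolated)
Conditions: LiN(iPr)2 (1.3 equiv), THF, −78 °C; CO2 (g), −78 °C → rt; aq. HCl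
Reagents that add atoms: carbon dioxide O=C=O
Why: Lateral lithiation of an ortho‑toluate removes a proton only from the C6 methyl, whose anion is conjugated with the ester (the C3 methyl and the OCH2Ph groups are not so activated), and carboxylation of that benzylic anion gives the homophthalic half ester.

Step 3
Reactants: 4 2‑[3,5‑bis(benzyloxy)‑2‑(methoxycarbonyl)‑4‑methylphenyl]acetic acid
Product: 5 2,4‑bis(benzyloxy)‑6‑(carboxymethyl)‑3‑methylbenzoic acid
Conditions: KOH (10 equiv), DMSO/H2O 4:1, 100 °C; aq. HCl to pH 2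
Reagents that add atoms: water O
Why: Forcing saponification cleaves the di‑ortho‑substituted methyl benzoate, while benzyl ethers and the arylacetate are inert to hydroxide.

Step 4
Reactants: 5 2,4‑bis(benzyloxy)‑6‑(carboxymethyl)‑3‑methylbenzoic acid
Product: 6 6,8‑bis(benzyloxy)‑7‑methylisochromane‑1,3‑dione
Conditions: Ac2O (3 equiv), toluene, 90 °C; evaporate
Reagents that add atoms: none
Why: Cyclodehydration of a homophthalic acid to its six‑membered anhydride by Ac2O, run without base so that the acidic C4 methylene is not acetylated.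

Step 5
Reactants: 6 6,8‑bis(benzyloxy)‑7‑methylisochromane‑1,3‑dione; 7 acetaldehyde
Product: 8 (3R)‑6,8‑bis(benzyloxy)‑3,7‑dimethyl‑1‑oxoisochromane‑4‑carboxylic acid (C4 epimer mixture, trans expected to predominate)
Conditions: 7 (3 equiv, freshly distilled), 3‑{[3,5‑bis(trifluoromethyl)phenyl]amino}‑4‑[(6′‑methoxycinchonan‑9‑yl)amino]cyclobut‑3‑ene‑1,2‑dione (5 mol%; 9‑epi‑quinidine or 9‑epi‑quinine series, using the pseudoenantiomer that gives the (3R)‑lactone), MTBE, −30 °C, sealed vessel; aq. HCl wash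
Reagents that add atoms: none
Why: The quinuclidine nitrogen of the catalyst enolises the anhydride at C4, its only enolisable site, while the squaramide N–H pair hydrogen‑bonds acetaldehyde; the enol adds to the Si face of the aldehyde to form C3–C4, and the aldolate then attacks the aryl‑bound anhydride carbonyl C1, opening the anhydride and leaving the former aliphatic carbonyl as the C4 carboxylic acid. The closest known reaction is the cinchona‑squaramide‑catalysed formal [4+2] cycloaddition of enolisable homophthalic anhydrides with aldehydes to 3‑substituted 1‑oxoisochromane‑4‑carboxylic acids, applied here to acetaldehyde and a 6,8‑dialkoxy anhydride. The δ‑lactone ring closes by 6‑exo‑trig acyl substitution at C1 (O2–C1), the alternative attack on the aliphatic carbonyl being a strained 4‑exo closure to a β‑lactone. C3 is set as R by the catalyst alone, since neither partner carries a stereocentre, and C4 needs no control because its carboxyl is removed in step 6. The step needs enantiofacial selectivity at the aldehyde and clean cross‑reaction: a tertiary amine cannot form an enamine with acetaldehyde, the low temperature holds back its self‑aldol, and the benzyl ethers keep the phenols from acylating the anhydride.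

Step 6
Reactants: 8 (3R)‑6,8‑bis(benzyloxy)‑3,7‑dimethyl‑1‑oxoisochromane‑4‑carboxylic acid
Product: 9 (3R)‑6,8‑bis(benzyloxy)‑3,7‑dimethylisochroman‑1‑one
Conditions: 9‑mesityl‑10‑phenylacridinium tetrafluoroborate (5 mol%), (PhS)2 (10 mol%), iPr2NEt (20 mol%), CF3CH2OH, 450 nm LEDs, rt, degassed
Reagents that add atoms: none
Why: Photoredox hydrodecarboxylation: the excited acridinium oxidises the carboxylate, loss of CO2 leaves a benzylic C4 radical, and thiophenol formed from the disulfide returns a hydrogen atom, which erases the C4 centre while the non‑benzylic C3–O bond and its configuration are untouched.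

Step 7
Reactants: 9 (3R)‑6,8‑bis(benzyloxy)‑3,7‑dimethylisochroman‑1‑one
Product: 10 (3R)‑6,8‑dihydroxy‑3,7‑dimethylisochroman‑1‑one
Conditions: H2 (1 atm), 10% Pd/C, EtOAc/MeOH, rt
Reagents that add atoms: none
Why: Hydrogenolysis of the aryl benzyl ethers over Pd/C leaves the homobenzylic lactone C3–O bond intact and turns C5 into a resorcinol‑type nucleophile for step 11.

Step 8
Reactants: 11 4‑hydroxy‑2,6‑dimethoxybenzaldehyde
Product: 12 3‑acetyl‑4‑hydroxy‑2,6‑dimethoxybenzaldehyde
Conditions: Ac2O (1.2 equiv), BF3·OEt2 (3 equiv), AcOH, 70 °C; poured into aq. NaOAc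
Reagents that add atoms: acetic anhydride CC(=O)OC(C)=O
Why: Friedel–Crafts acetylation under the BF3 conditions used for acylphloroglucinols gives one acetophenone, because the two free ring positions are equivalent by symmetry and each is ortho to OH, ortho to one OMe and para to the other.

Step 9
Reactants: 12 3‑acetyl‑4‑hydroxy‑2,6‑dimethoxybenzaldehyde
Product: 14 5,7‑dimethoxy‑2‑methyl‑4‑oxo‑4H‑chromene‑6‑carbaldehyde, via aryl 1,3‑diketone 13 (not isolated)
Conditions: LiN(SiMe3)2 (3.5 equiv), THF, −78 °C; AcCl (1.05 equiv), −78 → 0 °C; aq. HCl; then AcOH, cat. H2SO4, 50 °C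
Reagents that add atoms: acetyl chloride CC(=O)Cl
Why: Acetylation of the phenoxide–enolate dianion (Claisen/Baker–Venkataraman manifold) gives the 1,3‑diketone, whose phenol adds to the distal carbonyl and dehydrates under acid to the 2‑methylchromone (O1–C2 closure of the pyranone ring); at −78 °C the formyl group, para to the phenoxide and flanked by two OMe groups, is a poor electrophile.

Step 10
Reactants: 14 5,7‑dimethoxy‑2‑methyl‑4‑oxo‑4H‑chromene‑6‑carbaldehyde
Product: 15 6‑(hydroxymethyl)‑5,7‑dimethoxy‑2‑methyl‑4H‑chromen‑4‑one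
Conditions: NaBH4 (0.5 equiv), MeOH/CH2Cl2, 0 °C; aq. NaHCO3 work‑up
Reagents that add atoms: none
Why: Borohydride reduces the aldehyde much faster than the electron‑rich chromone (a vinylogous ester), giving the benzylic alcohol that serves as the cation precursor.

Step 11
Reactants: 10 (3R)‑6,8‑dihydroxy‑3,7‑dimethylisochroman‑1‑one; 15 6‑(hydroxymethyl)‑5,7‑dimethoxy‑2‑methyl‑4H‑chromen‑4‑one
Product: 16 (3R)‑5‑[(5,7‑dimethoxy‑2‑methyl‑4‑oxo‑4H‑chromen‑6‑yl)methyl]‑6,8‑dihydroxy‑3,7‑dimethylisochroman‑1‑one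
Conditions: 10 (1.5 equiv), TsOH·H2O (10 mol%), (CF3)2CHOH/CH2Cl2 1:4, 0 °C → rt; 15 added over 2 h
Reagents that add atoms: none
Why: Dehydrative Friedel–Crafts benzylation: acid ionises 15 to a benzylic cation stabilised by two ortho OMe groups and the para ring oxygen, and C5 of 10 (its only unsubstituted ring carbon, ortho to 6‑OH and para to 8‑OH) captures it, with any O‑benzylation reversible under the acid and slow addition of 15 to excess 10 working against self‑condensation at chromone C8.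

Step 12
Reactants: 16 (3R)‑5‑[(5,7‑dimethoxy‑2‑methyl‑4‑oxo‑4H‑chromen‑6‑yl)methyl]‑6,8‑dihydroxy‑3,7‑dimethylisochroman‑1‑one
Product: 17 (3R)‑6,8‑dihydroxy‑5‑[(5‑hydroxy‑7‑methoxy‑2‑methyl‑4‑oxo‑4H‑chromen‑6‑yl)methyl]‑3,7‑dimethylisochroman‑1‑one (CNP0180307.1)
Conditions: BCl3 (5 equiv), CH2Cl2, −78 → 0 °C; MeOH quench, aqueous work‑up
Reagents that add atoms: none
Why: BCl3 chelates between the chromone C4 carbonyl and the peri 5‑OMe and cleaves only that methyl ether, leaving the non‑chelated 7‑OMe, the lactone and C3 alone.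

**Compound list**

1 | methyl 2,4‑dihydroxy‑3,6‑dimethylbenzoate (atraric acid) | COC(=O)c1c(C)cc(O)c(C)c1O | starting material
2 | methyl 2,4‑bis(benzyloxy)‑3,6‑dimethylbenzoate | COC(=O)c1c(C)cc(OCc2ccccc2)c(C)c1OCc1ccccc1 | intermediate
3 | [3,5‑bis(benzyloxy)‑2‑(methoxycarbonyl)‑4‑methylbenzyl]lithium (laterally lithiated toluate) | COC(=O)c1c(C[Li])cc(OCc2ccccc2)c(C)c1OCc1ccccc1 | intermediate (not isolated)
4 | 2‑[3,5‑bis(benzyloxy)‑2‑(methoxycarbonyl)‑4‑methylphenyl]acetic acid | COC(=O)c1c(CC(=O)O)cc(OCc2ccccc2)c(C)c1OCc1ccccc1 | intermediate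
5 | 2,4‑bis(benzyloxy)‑6‑(carboxymethyl)‑3‑methylbenzoic acid | OC(=O)Cc1cc(OCc2ccccc2)c(C)c(OCc2ccccc2)c1C(=O)O | intermediate
6 | 6,8‑bis(benzyloxy)‑7‑methylisochromane‑1,3‑dione | O=C1Cc2cc(OCc3ccccc3)c(C)c(OCc3ccccc3)c2C(=O)O1 | intermediate
7 | acetaldehyde | CC=O | starting material
8 | (3R)‑6,8‑bis(benzyloxy)‑3,7‑dimethyl‑1‑oxoisochromane‑4‑carboxylic acid (C4 epimer mixture) | C[C@@H]1C(C(=O)O)c2cc(OCc3ccccc3)c(C)c(OCc3ccccc3)c2C(=O)O1 | intermediate
9 | (3R)‑6,8‑bis(benzyloxy)‑3,7‑dimethylisochroman‑1‑one | C[C@@H]1Cc2cc(OCc3ccccc3)c(C)c(OCc3ccccc3)c2C(=O)O1 | intermediate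
10 | (3R)‑6,8‑dihydroxy‑3,7‑dimethylisochroman‑1‑one | C[C@@H]1Cc2cc(O)c(C)c(O)c2C(=O)O1 | intermediate
11 | 4‑hydroxy‑2,6‑dimethoxybenzaldehyde | COc1cc(O)cc(OC)c1C=O | starting material
12 | 3‑acetyl‑4‑hydroxy‑2,6‑dimethoxybenzaldehyde | COc1cc(O)c(C(C)=O)c(OC)c1C=O | intermediate
13 | 4‑hydroxy‑2,6‑dimethoxy‑3‑(3‑oxobutanoyl)benzaldehyde (aryl 1,3‑diketone) | COc1cc(O)c(C(=O)CC(C)=O)c(OC)c1C=O | intermediate (not isolated)
14 | 5,7‑dimethoxy‑2‑methyl‑4‑oxo‑4H‑chromene‑6‑carbaldehyde | COc1cc2oc(C)cc(=O)c2c(OC)c1C=O | intermediate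
15 | 6‑(hydroxymethyl)‑5,7‑dimethoxy‑2‑methyl‑4H‑chromen‑4‑one | COc1cc2oc(C)cc(=O)c2c(OC)c1CO | intermediate
16 | (3R)‑5‑[(5,7‑dimethoxy‑2‑methyl‑4‑oxo‑4H‑chromen‑6‑yl)methyl]‑6,8‑dihydroxy‑3,7‑dimethylisochroman‑1‑one | COc1cc2oc(C)cc(=O)c2c(OC)c1Cc1c(O)c(C)c(O)c2c1C[C@@H](C)OC2=O | intermediate
17 | (3R)‑6,8‑dihydroxy‑5‑[(5‑hydroxy‑7‑methoxy‑2‑methyl‑4‑oxo‑4H‑chromen‑6‑yl)methyl]‑3,7‑dimethylisochroman‑1‑one | COc1cc2oc(C)cc(=O)c2c(O)c1Cc1c(O)c(C)c(O)c2c1C[C@@H](C)OC2=O | target

**Step count and risks**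

Total steps: 12. Longest linear sequence: 9 (steps 1–7, 11, 12); steps 8–10 form the three‑step chromone branch.

Steps most likely to fail:

1. Step 5. Acetaldehyde is small, volatile and enolisable, so facial discrimination by the catalyst may be poor. Ring closure at the carbonyl flanked by the peri benzyloxy group may also be slow, letting a reversible aldol step erode selectivity or conversion. Fallback, from the lithiated toluate 3 (made from 2 as in step 2), returning at 9: 3 is acylated with N‑methoxy‑N‑methylacetamide (THF, −78 °C, aq. HCl work‑up) to give methyl 2,4‑bis(benzyloxy)‑3‑methyl‑6‑(2‑oxopropyl)benzoate F1. An (R)‑selective ketoreductase (NADPH recycled with iPrOH, buffer/DMSO, 30 °C) should reduce the ketone to methyl 2,4‑bis(benzyloxy)‑6‑[(2R)‑2‑hydroxypropyl]‑3‑methylbenzoate F2. NaH in THF then closes the lactone with loss of methanol to give 9. The stereocentre would then come from an enzymatic ketone reduction, and steps 3–6 fall away.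

2. Step 11. The benzylic cation may be captured by C8 of a second chromone molecule (self‑condensation and oligomerisation) faster than by the hindered C5 of 10. Fallback, from 9 and 15, returning at 17: 9 is brominated at its only aromatic C–H with NBS in MeCN to give (3R)‑6,8‑bis(benzyloxy)‑5‑bromo‑3,7‑dimethylisochroman‑1‑one F3. Alcohol 15 is converted with SOCl2 (CH2Cl2, 0 °C) into 6‑(chloromethyl)‑5,7‑dimethoxy‑2‑methyl‑4H‑chromen‑4‑one F4. Zinc dust with LiCl in THF inserts to give [(5,7‑dimethoxy‑2‑methyl‑4‑oxo‑4H‑chromen‑6‑yl)methyl]zinc chloride F5. Negishi coupling of F3 with F5 (Pd(OAc)2, SPhos, THF, 50 °C) joins the halves as (3R)‑6,8‑bis(benzyloxy)‑5‑[(5,7‑dimethoxy‑2‑methyl‑4‑oxo‑4H‑chromen‑6‑yl)methyl]‑3,7‑dimethylisochroman‑1‑one F6. BCl3 with pentamethylbenzene (CH2Cl2, −78 → 0 °C) then removes both benzyl groups and the chelated 5‑O‑methyl in one operation to give 17. Steps 7 and 12 fall away.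

3. Step 9. The enolate or the silylamide base may add to the unprotected formyl group (intermolecular aldol or imine formation) instead of undergoing clean C‑acetylation. Fallback, from 12, returning at 14: 12 is masked with HC(OMe)3 and cat. TsOH·H2O in MeOH as 1‑[3‑(dimethoxymethyl)‑6‑hydroxy‑2,4‑dimethoxyphenyl]ethan‑1‑one F7. A classical Claisen condensation (NaH, EtOAc, THF, reflux; aq. HCl quench at 0 °C) gives 1‑[3‑(dimethoxymethyl)‑6‑hydroxy‑2,4‑dimethoxyphenyl]butane‑1,3‑dione F8. Aqueous HCl in AcOH at 50 °C cyclodehydrates the diketone and hydrolyses the acetal to give 14.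

**Further compounds**

F1 | step 5 | methyl 2,4‑bis(benzyloxy)‑3‑methyl‑6‑(2‑oxopropyl)benzoate | COC(=O)c1c(CC(C)=O)cc(OCc2ccccc2)c(C)c1OCc1ccccc1
F2 | step 5 | methyl 2,4‑bis(benzyloxy)‑6‑[(2R)‑2‑hydroxypropyl]‑3‑methylbenzoate | COC(=O)c1c(C[C@@H](C)O)cc(OCc2ccccc2)c(C)c1OCc1ccccc1
F3 | step 11 | (3R)‑6,8‑bis(benzyloxy)‑5‑bromo‑3,7‑dimethylisochroman‑1‑one | C[C@@H]1Cc2c(Br)c(OCc3ccccc3)c(C)c(OCc3ccccc3)c2C(=O)O1
F4 | step 11 | 6‑(chloromethyl)‑5,7‑dimethoxy‑2‑methyl‑4H‑chromen‑4‑one | COc1cc2oc(C)cc(=O)c2c(OC)c1CCl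
F5 | step 11 | [(5,7‑dimethoxy‑2‑methyl‑4‑oxo‑4H‑chromen‑6‑yl)methyl]zinc chloride | COc1cc2oc(C)cc(=O)c2c(OC)c1C[Zn]Cl
F6 | step 11 | (3R)‑6,8‑bis(benzyloxy)‑5‑[(5,7‑dimethoxy‑2‑methyl‑4‑oxo‑4H‑chromen‑6‑yl)methyl]‑3,7‑dimethylisochroman‑1‑one | COc1cc2oc(C)cc(=O)c2c(OC)c1Cc1c(OCc3ccccc3)c(C)c(OCc3ccccc3)c2c1C[C@@H](C)OC2=O
F7 | step 9 | 1‑[3‑(dimethoxymethyl)‑6‑hydroxy‑2,4‑dimethoxyphenyl]ethan‑1‑one | COc1cc(O)c(C(C)=O)c(OC)c1C(OC)OC
F8 | step 9 | 1‑[3‑(dimethoxymethyl)‑6‑hydroxy‑2,4‑dimethoxyphenyl]butane‑1,3‑dione | COc1cc(O)c(C(=O)CC(C)=O)c(OC)c1C(OC)OC
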